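**Retrosynthetic overview**

1. The triene is cut at its first double bond (Horner–Wadsworth–Emmons, last step), leaving a saturated C9 aldehyde on the peroxylactone core and a C7 dienyl phosphonate.
2. The lactone C4–O bond and the C5–H bond come from iodolactonisation and deiodination of a 3,6-dihydro-1,2-dioxin-3-ylacetic acid; the C3 side chain sets the quaternary C4 centre through the obligatory cis ring fusion.
3. The dioxane ring is closed at C4–C5 by ring-closing metathesis of an acyclic bis-allylic peroxide, with the O1–O2 bond as tether. The enabling feature: C4 [C(CH3)–O] and C5 (CH2) are the two dioxane carbons remote from the peroxide, and C4, with its methyl group and lactone oxygen, is the Markovnikov hydro-acyloxylation product of a trisubstituted C4=C5 olefin.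
4. The acyclic peroxide comes from catalyst-controlled oxa-Michael addition (sets C3) of a tertiary β-hydroxy hydroperoxide to 4-methylpenta-2,4-dienal; C6 comes from (S)-2-methylglycidol through epoxide perhydrolysis with inversion.
5. Ring order: dihydrodioxine first, γ-lactone second.

Key step: step 10

Remark (numbering): ring atoms are numbered as in the 1,2-dioxane: O1, O2, C3 (CH–O, ring fusion), C4 (C(CH3)–O of the lactone, ring fusion), C5 (CH2), C6 (C(CH3)(chain)).
Remark (assumption): the sense of induction in step 6 is taken from the usual shielding model of diarylprolinol silyl ether iminium ions; if it proves opposite, the antipodal catalyst is used.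

**Route**

Step 1
Reactants: 1 8-bromooctan-1-ol
Product: 2 [(8-bromooctyl)oxy](tert-butyl)diphenylsilane
Conditions: TBDPSCl, imidazole, CH2Cl2, 0 °C → rt
Reagents that add atoms: tert-butyl(chloro)diphenylsilane, CC(C)(C)[Si](Cl)(c1ccccc1)c1ccccc1
Why: Imidazole-mediated silylation of a primary alcohol gives a silyl ether that should survive the Grignard step and the acidic perhydrolysis of step 4.

Step 2
Reactants: 2 [(8-bromooctyl)oxy](tert-butyl)diphenylsilane; 3 (S)-2-methylglycidol
Product: 5 (R)-11-[(tert-butyldiphenylsilyl)oxy]-2-methylundecane-1,2-diol, via Grignard reagent 4 (not isolated)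
Conditions: Mg, THF, rt; then 3 (0.45 equiv), CuI (10 mol%), THF, −30 → 0 °C; aq. NH4Cl
Reagents that add atoms: none
Why: Copper-catalysed SN2 opening of the 2,2-disubstituted epoxide at its CH2 terminus (one equivalent of Grignard reagent serving as base for the hydroxyl group) attaches the chain without touching the quaternary stereocentre, whose label changes from S to R only through CIP priorities.

Step 3
Reactants: 5 (R)-11-[(tert-butyldiphenylsilyl)oxy]-2-methylundecane-1,2-diol
Product: 7 (R)-tert-butyl{[9-(2-methyloxiran-2-yl)nonyl]oxy}diphenylsilane, via primary tosylate 6 (not isolated)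
Conditions: TsCl (1.05 equiv), Et3N, Bu2SnO (2 mol%), CH2Cl2, 0 °C; then K2CO3, MeOH, rt
Reagents that add atoms: none
Why: Selective sulfonylation of the primary hydroxyl and intramolecular Williamson closure by the tertiary alkoxide give the epoxide with the C–O bond at the stereocentre untouched (retention).

Step 4
Reactants: 7 (R)-tert-butyl{[9-(2-methyloxiran-2-yl)nonyl]oxy}diphenylsilane
Product: 8 (S)-11-[(tert-butyldiphenylsilyl)oxy]-2-hydroperoxy-2-methylundecan-1-ol
Conditions: anhydrous H2O2 in Et2O (excess), phosphomolybdic acid (3 mol%), rt (blast shield)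
Reagents that add atoms: hydrogen peroxide, OO
Why: Phosphomolybdic acid-catalysed perhydrolysis of a 2,2-disubstituted epoxide takes place at the more substituted carbon in a borderline SN2 manner, so the tertiary hydroperoxide should form with inversion, which sets C6 as S.

Step 5
Reactants: 9 methacrolein; 10 (triphenylphosphoranylidene)acetaldehyde
Product: 11 (E)-4-methylpenta-2,4-dienal
Conditions: 9 (3 equiv), CH2Cl2, 40 °C
Reagents that add atoms: none
Why: Wittig olefination with the stabilised formyl ylide is E-selective, and the excess of methacrolein suppresses a second homologation.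

Step 6
Reactants: 8 (S)-11-[(tert-butyldiphenylsilyl)oxy]-2-hydroperoxy-2-methylundecan-1-ol; 11 (E)-4-methylpenta-2,4-dienal
Product: 12 (S)-3-({(S)-11-[(tert-butyldiphenylsilyl)oxy]-1-hydroxy-2-methylundecan-2-yl}peroxy)-4-methylpent-4-enal
Conditions: 11 (3 equiv), (S)-2-[diphenyl(triethylsilyloxy)methyl]pyrrolidine (20 mol%), PhCO2H (20 mol%), toluene, 0 °C
Reagents that add atoms: none
Why: Iminium-catalysed asymmetric β-peroxidation of an enal (oxa-Michael addition of an alkyl hydroperoxide, the α-nucleophilic OOH reacting in preference to the neopentyl OH) should give the β-peroxy aldehyde, the 3S centre being set by the catalyst, whose diaryl(silyloxy)methyl group blocks one β-face of the E,s-trans iminium ion while the remote C6 centre does not interfere.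

Step 7
Reactants: 12 (S)-3-({(S)-11-[(tert-butyldiphenylsilyl)oxy]-1-hydroxy-2-methylundecan-2-yl}peroxy)-4-methylpent-4-enal
Product: 13 (S)-3-({(S)-11-[(tert-butyldiphenylsilyl)oxy]-1-hydroxy-2-methylundecan-2-yl}peroxy)-4-methylpent-4-enoic acid
Conditions: NaClO2, NaH2PO4, 2-methyl-2-butene, t-BuOH–H2O, 0 °C → rt
Reagents that add atoms: sodium chlorite, [Na+].[O-]Cl=O
Why: Pinnick oxidation takes the aldehyde to the acid under buffered conditions that leave the dialkyl peroxide, the primary alcohol and (with the chlorine scavenger) the isopropenyl group untouched.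

Step 8
Reactants: 13 (S)-3-({(S)-11-[(tert-butyldiphenylsilyl)oxy]-1-hydroxy-2-methylundecan-2-yl}peroxy)-4-methylpent-4-enoic acid
Product: 14 (S)-3-({(S)-11-[(tert-butyldiphenylsilyl)oxy]-2-methyl-1-oxoundecan-2-yl}peroxy)-4-methylpent-4-enoic acid
Conditions: DMP, CH2Cl2, 0 °C → rt
Reagents that add atoms: none
Why: Dess–Martin oxidation of the neopentyl primary alcohol gives the non-enolisable α-peroxy aldehyde under non-basic conditions that the peroxide and the free acid tolerate.

Step 9
Reactants: 14 (S)-3-({(S)-11-[(tert-butyldiphenylsilyl)oxy]-2-methyl-1-oxoundecan-2-yl}peroxy)-4-methylpent-4-enoic acid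
Product: 15 (S)-3-({(S)-12-[(tert-butyldiphenylsilyl)oxy]-3-methyldodec-1-en-3-yl}peroxy)-4-methylpent-4-enoic acid
Conditions: KHMDS (1.0 equiv), THF, −78 °C; then Ph3P=CH2 (from Ph3PCH3Br, KHMDS; 1.5 equiv), −78 → 0 °C; aq. HCl to pH 3
Reagents that add atoms: methyltriphenylphosphonium bromide, C[P+](c1ccccc1)(c1ccccc1)c1ccccc1.[Br-]
Why: Wittig methylenation of the hindered, non-enolisable α-peroxy aldehyde should proceed cleanly because prior conversion of the acid into its carboxylate removes the acidic C–H that could trigger β-elimination of the peroxide.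

Step 10
Reactants: 15 (S)-3-({(S)-12-[(tert-butyldiphenylsilyl)oxy]-3-methyldodec-1-en-3-yl}peroxy)-4-methylpent-4-enoic acid
Product: 16 2-[(3S,6S)-6-{9-[(tert-butyldiphenylsilyl)oxy]nonyl}-4,6-dimethyl-3,6-dihydro-1,2-dioxin-3-yl]acetic acid
Conditions: (H2IMes)(PCy3)Cl2Ru=CHPh (10 mol%, two portions), degassed CH2Cl2 (5 mM), Ar sparge, 40 °C
Reagents that add atoms: none
Why: Proposed new method: the ruthenium alkylidene loads onto the vinyl group at C5 (a linalool-type tertiary allylic terminus), undergoes intramolecular [2+2] cycloaddition with the C4 isopropenyl group and cycloreverts with loss of ethylene, so that the C4=C5 bond forms while the pre-existing O1–O2 bond acts as tether. The closest known reaction types are ring-closing metathesis of vinyl/1,1-disubstituted dienes to trisubstituted cyclohexenes and ruthenium-catalysed cross-metathesis of alkenes that carry dialkyl peroxide groups, which indicates that the O–O bond can survive the catalyst. The six-membered 3,6-dihydro-1,2-dioxine is the only ring closed, by ring-closing metathesis between the two olefinic carbons attached to the peroxide-bearing carbons C3 and C6, which the gauche C–O–O–C tether holds in a 1,6-relationship. No stereocentre is formed: C3 and C6 are carried through unchanged, and the new trisubstituted olefin is the device through which C3 sets C4 in step 11. The step needs chemoselectivity for ring closure over oligomerisation and over ruthenium- or base-induced cleavage of the allylic peroxide; both olefins are hindered and slow to cross-metathesise, the reaction is run at high dilution in a neutral medium, and the free acid avoids a β-peroxy ester that could eliminate.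

Step 11
Reactants: 16 2-[(3S,6S)-6-{9-[(tert-butyldiphenylsilyl)oxy]nonyl}-4,6-dimethyl-3,6-dihydro-1,2-dioxin-3-yl]acetic acid
Product: 17 cis-fused γ-lactone of 2-[(3S,4R,5S,6S)-6-{9-[(tert-butyldiphenylsilyl)oxy]nonyl}-4-hydroxy-5-iodo-4,6-dimethyl-1,2-dioxan-3-yl]acetic acid (iodine anti to the lactone oxygen; the 4R label reflects only the CIP rank of the iodinated carbon)
Conditions: I2, NaHCO3, MeCN–H2O, 0 °C, dark
Reagents that add atoms: iodine, II
Why: Iodolactonisation (5-exo, Markovnikov at the tertiary C4) delivers the carboxylate to C4 from the face of the C3 side chain, so the cis-fused lactone and hence the quaternary C4 centre are set by C3, while iodine adds anti at C5.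

Step 12
Reactants: 17 cis-fused γ-lactone of 2-[(3S,4R,5S,6S)-6-{9-[(tert-butyldiphenylsilyl)oxy]nonyl}-4-hydroxy-5-iodo-4,6-dimethyl-1,2-dioxan-3-yl]acetic acid
Product: 18 cis-fused γ-lactone of 2-[(3S,4S,6S)-6-{9-[(tert-butyldiphenylsilyl)oxy]nonyl}-4-hydroxy-4,6-dimethyl-1,2-dioxan-3-yl]acetic acid
Conditions: Bu3SnH, Et3B/air (cat.), toluene, 0 °C → rt
Reagents that add atoms: none
Why: Radical-chain hydrodeiodination with tin hydride removes the auxiliary iodine, the C5 radical lying inside the dioxane ring where the collinear geometry for attack on the O–O bond cannot be reached, and C5 becomes a CH2 group so that no stereocentre is at stake.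

Step 13
Reactants: 18 cis-fused γ-lactone of 2-[(3S,4S,6S)-6-{9-[(tert-butyldiphenylsilyl)oxy]nonyl}-4-hydroxy-4,6-dimethyl-1,2-dioxan-3-yl]acetic acid
Product: 19 cis-fused γ-lactone of 2-[(3S,4S,6S)-4-hydroxy-6-(9-hydroxynonyl)-4,6-dimethyl-1,2-dioxan-3-yl]acetic acid
Conditions: HF·pyridine, pyridine–THF, 0 °C → rt
Reagents that add atoms: none
Why: Fluoride cleavage of the silyl ether under weakly acidic conditions spares the base-labile β-peroxy lactone.

Step 14
Reactants: 19 cis-fused γ-lactone of 2-[(3S,4S,6S)-4-hydroxy-6-(9-hydroxynonyl)-4,6-dimethyl-1,2-dioxan-3-yl]acetic acid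
Product: 20 cis-fused γ-lactone of 2-[(3S,4S,6S)-4-hydroxy-4,6-dimethyl-6-(9-oxononyl)-1,2-dioxan-3-yl]acetic acid
Conditions: DMP, CH2Cl2, 0 °C → rt
Reagents that add atoms: none
Why: Dess–Martin oxidation gives the aldehyde without base, so the β-peroxy lactone is not exposed to elimination.

Step 15
Reactants: 21 (2E,4E)-hepta-2,4-dienal
Product: 22 (2E,4E)-hepta-2,4-dien-1-ol
Conditions: NaBH4, MeOH, 0 °C
Reagents that add atoms: none
Why: Borohydride reduces the conjugated aldehyde in the 1,2-sense and leaves the diene geometry unchanged.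

Step 16
Reactants: 22 (2E,4E)-hepta-2,4-dien-1-ol
Product: 23 (2E,4E)-1-bromohepta-2,4-diene
Conditions: PBr3 (0.4 equiv), Et2O, −10 °C
Reagents that add atoms: phosphorus tribromide, BrP(Br)Br
Why: Low-temperature bromination of the primary dienylic alcohol by SN2 displacement of the phosphite ester should retain the E,E geometry.

Step 17
Reactants: 23 (2E,4E)-1-bromohepta-2,4-diene
Product: 24 diethyl [(2E,4E)-hepta-2,4-dien-1-yl]phosphonate
Conditions: P(OEt)3, neat, 90 °C, EtBr distilled off
Reagents that add atoms: triethyl phosphite, CCOP(OCC)OCC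
Why: Michaelis–Arbuzov reaction of the primary dienylic bromide gives the linear phosphonate.

Step 18
Reactants: 20 cis-fused γ-lactone of 2-[(3S,4S,6S)-4-hydroxy-4,6-dimethyl-6-(9-oxononyl)-1,2-dioxan-3-yl]acetic acid; 24 diethyl [(2E,4E)-hepta-2,4-dien-1-yl]phosphonate
Product: 26 cis-fused γ-lactone of 2-[(3S,4S,6S)-6-[(9E,11E,13E)-hexadeca-9,11,13-trien-1-yl]-4-hydroxy-4,6-dimethyl-1,2-dioxan-3-yl]acetic acid, via sodiated phosphonate 25 (not isolated)
Conditions: 24 (1.5 equiv), NaHMDS (1.4 equiv), THF, −78 °C; then 20, −78 °C → rt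
Reagents that add atoms: none
Why: Horner–Wadsworth–Emmons olefination with the pre-formed allylic phosphonate carbanion (no free amide base) should form the new disubstituted double bond mainly E, the 11E,13E geometry being carried in by the reagent and no stereocentre of the core being touched.

**Compound list**

1 | 8-bromooctan-1-ol | OCCCCCCCCBr | starting material
2 | [(8-bromooctyl)oxy](tert-butyl)diphenylsilane | BrCCCCCCCCO[Si](c1ccccc1)(c1ccccc1)C(C)(C)C | intermediate
3 | (S)-2-methylglycidol | C[C@]1(CO)CO1 | starting material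
4 | {8-[(tert-butyldiphenylsilyl)oxy]octyl}magnesium bromide | Br[Mg]CCCCCCCCO[Si](c1ccccc1)(c1ccccc1)C(C)(C)C | intermediate
5 | (R)-11-[(tert-butyldiphenylsilyl)oxy]-2-methylundecane-1,2-diol | C[C@](O)(CO)CCCCCCCCCO[Si](c1ccccc1)(c1ccccc1)C(C)(C)C | intermediate
6 | (R)-11-[(tert-butyldiphenylsilyl)oxy]-2-hydroxy-2-methylundecyl 4-methylbenzenesulfonate | C[C@](O)(COS(=O)(=O)c1ccc(C)cc1)CCCCCCCCCO[Si](c1ccccc1)(c1ccccc1)C(C)(C)C | intermediate
7 | (R)-tert-butyl{[9-(2-methyloxiran-2-yl)nonyl]oxy}diphenylsilane | C[C@@]1(CCCCCCCCCO[Si](c2ccccc2)(c2ccccc2)C(C)(C)C)CO1 | intermediate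
8 | (S)-11-[(tert-butyldiphenylsilyl)oxy]-2-hydroperoxy-2-methylundecan-1-ol | C[C@](OO)(CCCCCCCCCO[Si](c1ccccc1)(c1ccccc1)C(C)(C)C)CO | intermediate
9 | methacrolein | CC(=C)C=O | starting material
10 | (triphenylphosphoranylidene)acetaldehyde | O=CC=P(c1ccccc1)(c1ccccc1)c1ccccc1 | starting material
11 | (E)-4-methylpenta-2,4-dienal | C=C(C)/C=C/C=O | intermediate
12 | (S)-3-({(S)-11-[(tert-butyldiphenylsilyl)oxy]-1-hydroxy-2-methylundecan-2-yl}peroxy)-4-methylpent-4-enal | O=CC[C@@H](C(C)=C)OO[C@](C)(CO)CCCCCCCCCO[Si](c1ccccc1)(c1ccccc1)C(C)(C)C | intermediate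
13 | (S)-3-({(S)-11-[(tert-butyldiphenylsilyl)oxy]-1-hydroxy-2-methylundecan-2-yl}peroxy)-4-methylpent-4-enoic acid | OC(=O)C[C@@H](C(C)=C)OO[C@](C)(CO)CCCCCCCCCO[Si](c1ccccc1)(c1ccccc1)C(C)(C)C | intermediate
14 | (S)-3-({(S)-11-[(tert-butyldiphenylsilyl)oxy]-2-methyl-1-oxoundecan-2-yl}peroxy)-4-methylpent-4-enoic acid | OC(=O)C[C@@H](C(C)=C)OO[C@](C)(C=O)CCCCCCCCCO[Si](c1ccccc1)(c1ccccc1)C(C)(C)C | intermediate
15 | (S)-3-({(S)-12-[(tert-butyldiphenylsilyl)oxy]-3-methyldodec-1-en-3-yl}peroxy)-4-methylpent-4-enoic acid | OC(=O)C[C@@H](C(C)=C)OO[C@](C)(C=C)CCCCCCCCCO[Si](c1ccccc1)(c1ccccc1)C(C)(C)C | intermediate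
16 | 2-[(3S,6S)-6-{9-[(tert-butyldiphenylsilyl)oxy]nonyl}-4,6-dimethyl-3,6-dihydro-1,2-dioxin-3-yl]acetic acid | OC(=O)C[C@@H]1OO[C@@](C)(CCCCCCCCCO[Si](c2ccccc2)(c2ccccc2)C(C)(C)C)C=C1C | intermediate
17 | cis-fused γ-lactone of 2-[(3S,4R,5S,6S)-6-{9-[(tert-butyldiphenylsilyl)oxy]nonyl}-4-hydroxy-5-iodo-4,6-dimethyl-1,2-dioxan-3-yl]acetic acid | CC(C)(C)[Si](c3ccccc3)(c3ccccc3)OCCCCCCCCC[C@@]1(C)[C@@H](I)[C@]2(C)OC(=O)C[C@@H]2OO1 | intermediate
18 | cis-fused γ-lactone of 2-[(3S,4S,6S)-6-{9-[(tert-butyldiphenylsilyl)oxy]nonyl}-4-hydroxy-4,6-dimethyl-1,2-dioxan-3-yl]acetic acid | CC(C)(C)[Si](c3ccccc3)(c3ccccc3)OCCCCCCCCC[C@@]1(C)C[C@]2(C)OC(=O)C[C@@H]2OO1 | intermediate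
19 | cis-fused γ-lactone of 2-[(3S,4S,6S)-4-hydroxy-6-(9-hydroxynonyl)-4,6-dimethyl-1,2-dioxan-3-yl]acetic acid | OCCCCCCCCC[C@@]1(C)C[C@]2(C)OC(=O)C[C@@H]2OO1 | intermediate
20 | cis-fused γ-lactone of 2-[(3S,4S,6S)-4-hydroxy-4,6-dimethyl-6-(9-oxononyl)-1,2-dioxan-3-yl]acetic acid | O=CCCCCCCCC[C@@]1(C)C[C@]2(C)OC(=O)C[C@@H]2OO1 | intermediate
21 | (2E,4E)-hepta-2,4-dienal | CC/C=C/C=C/C=O | starting material
22 | (2E,4E)-hepta-2,4-dien-1-ol | CC/C=C/C=C/CO | intermediate
23 | (2E,4E)-1-bromohepta-2,4-diene | CC/C=C/C=C/CBr | intermediate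
24 | diethyl [(2E,4E)-hepta-2,4-dien-1-yl]phosphonate | CC/C=C/C=C/CP(=O)(OCC)OCC | intermediate
25 | sodium salt of the α-carbanion of 24 | CC/C=C/C=C/[CH-]P(=O)(OCC)OCC.[Na+] | intermediate
26 | cis-fused γ-lactone of 2-[(3S,4S,6S)-6-[(9E,11E,13E)-hexadeca-9,11,13-trien-1-yl]-4-hydroxy-4,6-dimethyl-1,2-dioxan-3-yl]acetic acid | CC/C=C/C=C/C=C/CCCCCCCC[C@@]1(C)C[C@]2(C)OC(=O)C[C@@H]2OO1 | target

**Step count and risks**

Total step count: 18. Longest linear sequence: 14 steps (steps 1–4, 6–14 and 18).

Step 10 (ring-closing metathesis through the peroxide tether). What may go wrong: cleavage of the allylic O–O bond by the ruthenium(II) centre, olefin isomerisation by ruthenium hydrides formed on catalyst decay, or failure to initiate and close at two hindered olefins before the catalyst dies. The fallback uses known chemistry and closes the dioxane at oxygen instead of at carbon; it sets out from Grignard reagent 4 and comes back to the route at 18. Copper-catalysed coupling of 4 with 3-chloro-2-(chloromethyl)prop-1-ene gives the allylic chloride F1. Silver trifluoroacetate-promoted γ-alkylation of purchased 5-methyl-2-(trimethylsilyloxy)furan with F1 gives the racemic butenolide F2, from which the (S)-butenolide F3 is taken by preparative chromatography on a chiral phase. Cobalt-catalysed hydroperoxysilylation of the 1,1-disubstituted olefin (Co(thd)2, O2, Et3SiH; Mukaiyama–Isayama) gives the triethylsilyl peroxide F4 as both epimers at the new tertiary centre. Acidic methanolysis frees the hydroperoxide F5, and Et2NH in CF3CH2OH induces intramolecular oxa-Michael addition to the butenolide, which should give cis-fused 18 together with its C6 epimer F6; the two are separated by chromatography. The price is the loss of control at C6 and a resolution.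

Step 6 (asymmetric β-peroxidation). What may go wrong: closure of the β-peroxy enamine to an epoxy aldehyde with loss of the hydroperoxide as its alcohol, 1,6- instead of 1,4-addition to the dienal, acetalisation of the β-hydroxy hydroperoxide with the aldehyde to a 1,2,4-trioxane, or insufficient facial discrimination. The fallback sets out from 8 (with 11) and comes back at 12. Conjugate addition under tertiary-amine catalysis (Et3N cat., CF3CH2OH–CH2Cl2, 0 °C), in which neither an enamine nor an acidic medium is present, should give 12 together with its C3 epimer F7 without stereocontrol. The two diastereomers are separated by preparative HPLC, so that C3 is secured by separation and not by the catalyst.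

Step 18 (late olefination). What may go wrong: β-elimination of the peroxide from the lactone (retro-oxa-Michael) by base during the slow collapse of the phosphonate adduct, and incomplete E selectivity at the new double bond. The fallback sets out from 20 and comes back at 26. Two successive base-free Wittig homologations with the stabilised ylide 10 (benzene, 40–60 °C) give the (E)-enal F8 and then the (2E,4E)-dienal F9. Julia–Kocienski olefination of F9 with the pre-formed potassium salt of 1-phenyl-5-(propylsulfonyl)-1H-tetrazole at −78 °C, an alkyl sulfone/enal pairing that is usually E-selective and eliminates at low temperature, then gives 26.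

Further compounds
F1 | step 10 | tert-butyl{[10-(chloromethyl)undec-10-en-1-yl]oxy}diphenylsilane | C=C(CCl)CCCCCCCCCO[Si](c1ccccc1)(c1ccccc1)C(C)(C)C
F2 | step 10 | rac-5-{11-[(tert-butyldiphenylsilyl)oxy]-2-methylideneundecyl}-5-methylfuran-2(5H)-one | C=C(CCCCCCCCCO[Si](c2ccccc2)(c2ccccc2)C(C)(C)C)CC1(C)OC(=O)C=C1
F3 | step 10 | (S)-5-{11-[(tert-butyldiphenylsilyl)oxy]-2-methylideneundecyl}-5-methylfuran-2(5H)-one | C=C(CCCCCCCCCO[Si](c2ccccc2)(c2ccccc2)C(C)(C)C)C[C@]1(C)OC(=O)C=C1
F4 | step 10 | (S)-5-{11-[(tert-butyldiphenylsilyl)oxy]-2-methyl-2-[(triethylsilyl)peroxy]undecyl}-5-methylfuran-2(5H)-one (both epimers at the peroxide carbon) | CC[Si](CC)(CC)OOC(C)(CCCCCCCCCO[Si](c2ccccc2)(c2ccccc2)C(C)(C)C)C[C@]1(C)OC(=O)C=C1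
F5 | step 10 | (S)-5-{11-[(tert-butyldiphenylsilyl)oxy]-2-hydroperoxy-2-methylundecyl}-5-methylfuran-2(5H)-one (both epimers at the peroxide carbon) | OOC(C)(CCCCCCCCCO[Si](c2ccccc2)(c2ccccc2)C(C)(C)C)C[C@]1(C)OC(=O)C=C1
F6 | step 10 | C6 epimer of 18, cis-fused γ-lactone of 2-[(3S,4S,6R)-6-{9-[(tert-butyldiphenylsilyl)oxy]nonyl}-4-hydroxy-4,6-dimethyl-1,2-dioxan-3-yl]acetic acid | CC(C)(C)[Si](c3ccccc3)(c3ccccc3)OCCCCCCCCC[C@]1(C)C[C@]2(C)OC(=O)C[C@@H]2OO1
F7 | step 6 | (R)-3-({(S)-11-[(tert-butyldiphenylsilyl)oxy]-1-hydroxy-2-methylundecan-2-yl}peroxy)-4-methylpent-4-enal | O=CC[C@H](C(C)=C)OO[C@](C)(CO)CCCCCCCCCO[Si](c1ccccc1)(c1ccccc1)C(C)(C)C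
F8 | step 18 | cis-fused γ-lactone of 2-[(3S,4S,6S)-4-hydroxy-4,6-dimethyl-6-[(E)-11-oxoundec-9-en-1-yl]-1,2-dioxan-3-yl]acetic acid | O=C/C=C/CCCCCCCC[C@@]1(C)C[C@]2(C)OC(=O)C[C@@H]2OO1
F9 | step 18 | cis-fused γ-lactone of 2-[(3S,4S,6S)-4-hydroxy-4,6-dimethyl-6-[(9E,11E)-13-oxotrideca-9,11-dien-1-yl]-1,2-dioxan-3-yl]acetic acid | O=C/C=C/C=C/CCCCCCCC[C@@]1(C)C[C@]2(C)OC(=O)C[C@@H]2OO1
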